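**Retrosynthetic overview**
1. The benzylic C–O(alkyl) bond is made last. The target comes from (Z)-2-(angeloyloxymethyl)but-2-enoic acid and (R)-1-(3,4,5-trimethoxyphenyl)propan-1-ol by carboxylate SN2 with inversion.
2. The allylic CH2–O bond: the C10 acid is the dehydrogenative dimer of angelic acid, so it comes from 2 × angelic acid by directed C–H → C–O at the α-methyl group (new step).
3. The (R)-alcohol comes from 3,4,5-trimethoxybenzaldehyde and Et2Zn by catalytic asymmetric ethylation.
4. Both Z-alkenes are bought with angelic acid and never broken. Both carboxyl groups react only as O-nucleophiles, never as activated acyl groups.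
5. Rings: none is built for the target (the arene is bought). The only ring formed is a transient oxetan-2-one, opened in the same flask.

Assumption: the SMILES is taken at face value, so the benzylic carbon is (S) and both C=C bonds are Z (angelate type, CH3 cis to C=O).

**Step 1**
Reactants: 1 angelic acid, (Z)-2-methylbut-2-enoic acid (two molecules: one C–H partner, one O-nucleophile)
Product: 3 (Z)-2-({[(Z)-2-methylbut-2-enoyl]oxy}methyl)but-2-enoic acid, via (Z)-3-ethylideneoxetan-2-one 2 (not isolated)
Conditions: 1 (3.0 equiv), t-BuOOH (5.5 M in decane, 1.0 equiv, limiting), Pd(MeCN)2Cl2 (10 mol %), cis-2-acetamidocyclopentane-1-carboxylic acid (20 mol %), CsHCO3 (50 mol %), HFIP, 60 °C, 12 h; HFIP stripped, MeCN, 50 °C, 4 h, same flask; pH 3 work-up, excess 1 recovered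
Reagents that add atoms: none
Why: Proposed new method: carboxylate-directed Pd(II) cleavage of the α-methyl C–H of 1 gives a planar, strain-free five-membered palladacycle with no β-hydrogen (the vinylic H of the Z-acid points away from the carboxylate, so there is no vinyl C–H competitor), oxidation to Pd(IV) by t-BuOOH and C–O reductive elimination give the α-alkylidene β-lactone 2, and excess angelate then opens its unhindered allylic CH2–O carbon by SN2 (direct carboxylate attack on the Pd(IV)–CH2 carbon gives the same product), so no C=C bond is broken and both Z geometries carry over from 1; the closest known reaction type is the ligand-enabled Pd(II)/Pd(IV) β-C(sp3)–H lactonisation and acyloxylation of saturated α-branched free carboxylic acids with t-BuOOH, which has not been shown on the allylic methyl of an α,β-unsaturated acid or used as a dehydrogenative acid–acid dimerisation.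

**Step 2**
Reactants: 4 3,4,5-trimethoxybenzaldehyde
Product: 6 (R)-1-(3,4,5-trimethoxyphenyl)propan-1-ol, via ethylzinc alkoxide 5 (not isolated)
Conditions: Et2Zn (1.0 M in hexanes, 1.6 equiv), (+)-MIB [(2R)-3-exo-morpholinoisoborneol, 4 mol %], toluene, 0 °C, 12 h; sat. aq NH4Cl
Reagents that add atoms: diethylzinc, CC[Zn]CC
Why: Catalytic enantioselective dialkylzinc addition (Noyori-type amino-alcohol catalysis): the dinuclear zinc chelate of (+)-MIB delivers ethyl to the Re face of the aldehyde and so sets the (R) carbinol centre (the antipodal ligand gives the S series with aryl aldehydes), and the methoxy groups are inert.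

**Step 3**
Reactants: 3 (Z)-2-({[(Z)-2-methylbut-2-enoyl]oxy}methyl)but-2-enoic acid; 6 (R)-1-(3,4,5-trimethoxyphenyl)propan-1-ol
Product: 8 (S)-1-(3,4,5-trimethoxyphenyl)propyl (Z)-2-({[(Z)-2-methylbut-2-enoyl]oxy}methyl)but-2-enoate, via alkoxyphosphonium carboxylate 7 (not isolated)
Conditions: PPh3 (1.45 equiv) + DIAD (1.5 equiv), toluene, −20 °C (betaine preformed, no free PPh3 left); then 6 (1.0 equiv) and 3 (1.2 equiv), −20 → 0 °C, 6 h
Reagents that add atoms: none
Why: Mitsunobu esterification: the hydroxyl of 6 becomes the Ph3P+–O leaving group of 7 and the carboxylate of 3 displaces it by SN2 with inversion, (R)-6 → (S)-8, under neutral conditions in which neither Z-enoate is ever an activated acyl group, so Z→E isomerisation and SN2′ loss of the allylic angelate are avoided.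

**Compound list**
1 | angelic acid, (Z)-2-methylbut-2-enoic acid | C/C=C(/C)C(=O)O | starting material
2 | (Z)-3-ethylideneoxetan-2-one (CH3 cis to the lactone C=O) | C/C=C1/COC1=O | intermediate
3 | (Z)-2-({[(Z)-2-methylbut-2-enoyl]oxy}methyl)but-2-enoic acid | C/C=C(/C)C(=O)OC/C(=C/C)C(=O)O | intermediate
4 | 3,4,5-trimethoxybenzaldehyde | COc1cc(C=O)cc(OC)c1OC | starting material
5 | ethylzinc (R)-1-(3,4,5-trimethoxyphenyl)propan-1-olate | CC[C@@H](O[Zn]CC)c1cc(OC)c(OC)c(OC)c1 | intermediate
6 | (R)-1-(3,4,5-trimethoxyphenyl)propan-1-ol | CC[C@@H](O)c1cc(OC)c(OC)c(OC)c1 | intermediate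
7 | [(R)-1-(3,4,5-trimethoxyphenyl)propoxy]triphenylphosphonium salt of the carboxylate of 3 | CC[C@@H](O[P+](c1ccccc1)(c1ccccc1)c1ccccc1)c1cc(OC)c(OC)c(OC)c1.C/C=C(/C)C(=O)OC/C(=C/C)C(=O)[O-] | intermediate
8 | (S)-1-(3,4,5-trimethoxyphenyl)propyl (Z)-2-({[(Z)-2-methylbut-2-enoyl]oxy}methyl)but-2-enoate (CNP0198521.1) | C/C=C(/C)C(=O)OC/C(=C/C)C(=O)O[C@@H](CC)c1cc(OC)c(OC)c(OC)c1 | target

**Totals**
The route has 3 steps in total. The longest linear sequence is 2 steps (1 → 3 → 8, or 4 → 6 → 8).

**Steps most likely to fail**

1) Step 1, the proposed new step. There are four risks: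
- The C4 methyl of 1 is cis to the carboxylate and can be palladated through a six-membered ring, which would end in 3-methylfuran-2(5H)-one.
- Allyl slippage on Pd or reversible oxypalladation may leak Z to E.
- Acid 3 is itself a carboxylate and can open 2 to give a trimer, hence the excess of 1.
- Conjugate opening of 2 would give the branched 3-acyloxy-2-methylenebutanoic acid.

The risk sits on a one-pot reaction of a commercial acid, so it is cheap to test. The fallback uses known chemistry, sets out from 1 and comes back at 3. Commercial (E)-crotonaldehyde is α-iodinated (I2, K2CO3, cat. DMAP, THF–H2O, rt) to (Z)-2-iodobut-2-enal F1. This is reduced (NaBH4, MeOH, 0 °C) to (Z)-2-iodobut-2-en-1-ol F2. F2 is joined to 1 by Mitsunobu esterification (PPh3, DIAD, THF, 0 °C) to give (Z)-2-iodobut-2-en-1-yl (Z)-2-methylbut-2-enoate F3. The C–I bond of F3 is then hydroxycarbonylated with retention of geometry (PdCl2(PPh3)2, CO 1 atm, K2CO3, THF–H2O, rt) to give 3. This costs three extra steps.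

2) Step 3. The benzylic centre carries an electron-rich arene, so partial SN1 leakage (loss of ee) or elimination to the propenylarene is possible. The 4-OMe group is twisted out of conjugation by its two neighbours, which makes the cation much less stabilised than a 4-methoxybenzyl one. The fallback sets out from 4 and 3 and comes back at 8, and it forms the acyl–O bond with retention instead. Aldehyde 4 is ethylated as in step 2 but with (−)-MIB, giving (S)-1-(3,4,5-trimethoxyphenyl)propan-1-ol F4. Acid 3 is converted with 2,4,6-trichlorobenzoyl chloride and Et3N (toluene, rt) into (Z)-2-({[(Z)-2-methylbut-2-enoyl]oxy}methyl)but-2-enoic 2,4,6-trichlorobenzoic anhydride F5. F5 is heated with F4 in toluene at 75 °C without DMAP or any other nucleophilic catalyst, the non-isomerising variant used for angelates, to give 8.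

3) Step 2. The electron-rich aldehyde adds slowly, the ee may fall short, and the (+)-ligand is the less common antipode. The fallback sets out from 4 and comes back at 6, and it replaces asymmetric C–C formation with asymmetric ketone reduction. EtMgBr (THF, 0 °C) gives racemic 1-(3,4,5-trimethoxyphenyl)propan-1-ol F6. MnO2 (CH2Cl2, rt) gives 1-(3,4,5-trimethoxyphenyl)propan-1-one F7. Noyori transfer hydrogenation with RuCl(p-cymene)[(R,R)-TsDPEN] in HCO2H–Et3N (rt) gives (R)-6.

**Further compounds**
F1 | step 1 | (Z)-2-iodobut-2-enal | C/C=C(\I)C=O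
F2 | step 1 | (Z)-2-iodobut-2-en-1-ol | C/C=C(\I)CO
F3 | step 1 | (Z)-2-iodobut-2-en-1-yl (Z)-2-methylbut-2-enoate | C/C=C(/C)C(=O)OC/C(I)=C/C
F4 | step 3 | (S)-1-(3,4,5-trimethoxyphenyl)propan-1-ol | CC[C@H](O)c1cc(OC)c(OC)c(OC)c1
F5 | step 3 | (Z)-2-({[(Z)-2-methylbut-2-enoyl]oxy}methyl)but-2-enoic 2,4,6-trichlorobenzoic anhydride | C/C=C(/C)C(=O)OC/C(=C/C)C(=O)OC(=O)c1c(Cl)cc(Cl)cc1Cl
F6 | step 2 | racemic 1-(3,4,5-trimethoxyphenyl)propan-1-ol | CCC(O)c1cc(OC)c(OC)c(OC)c1
F7 | step 2 | 1-(3,4,5-trimethoxyphenyl)propan-1-one | CCC(=O)c1cc(OC)c(OC)c(OC)c1
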